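## Structural features

The target 16 is a linear chain of six six-membered carbocycles, A to F, joined by five CH2 bridges. Rings A and F are 2-butanoyl-4,4-dimethylcyclohexane-1,3,5-trione units (butyrylfilicinic acid residues, written as one dienol–enone tautomer). Rings B, C, D and E are hexasubstituted 3-butanoyl-2,4,6-trihydroxyphenyl units whose two remaining carbons carry the bridges. The molecule has no stereocentre, so none stand next to each other. Its constitution is twofold symmetric about the CH2 between rings C and D, which makes A/F, B/E and C/D pairwise equivalent. The fragile elements are the bridges between free polyphenol rings (they interchange in base by retro-Michael cleavage through quinone methides), the enolised β-triketone ends (they can cyclodehydrate onto a neighbouring phenol in strong acid) and the sixteen acidic, easily oxidised hydroxyls. The real difficulty is the order of bond formation: every ring is a carbon nucleophile and, once hydroxymethylated, an electrophile, so formaldehyde condensations of free units give statistical oligomers. The key step uses the fact that in rings B and E the ring carbon bonded to the inner bridge (towards ring C or D) is ortho to the free 4-hydroxyl para to the butanoyl group, so a bridge carbon tethered to that oxygen through sulfur can be passed to this ring carbon in a [2,3] shift.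

## Logic of the disconnections

16 to 15. The six phenolic O–H bonds of rings C and D are traced back to methoxymethyl ethers. Keeping these rings etherified to the end blocks their keto tautomers, so the three inner bridges cannot interchange in the base-mediated bridging step. When the acetals are finally cleaved, no nucleophilic ring C–H is left to capture the C1 fragment that they release. The skeleton is unchanged; the demand is an acid mild enough for the trione ends.

15 to 12 and two molecules of 13. Both bonds of each terminal bridge carbon are cut (ring B or E carbon to CH2, and CH2 to ring A or F carbon). These bridges join two free, acidic partners and are the most easily scrambled, so they are made last. The hexamer falls to a tetramer with one free aromatic carbon at each end and two identical triones. The forward step must cross-couple without joining two tetramers. This is met by first attaching the C1 unit to 12 as an aminomethyl group (14), so that no free aromatic C–H remains when 13 is added.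

13 to 3. The two C–CH3 bonds at one ring carbon are cut. The same monomer then serves both branches. The demand is tolerance of a poorly selective C-methylation at the start of a one-step branch.

12 to 11. Two C–H bonds on the bridge carbons between rings B/C and D/E are traced back to C–S bonds. Sulfur is the tether of the key step and is not part of the target. The forward step must cleave C–S reductively without touching four aryl ketones.

11 to 8 and two molecules of 3. This is the key cut: the bond between each sulfur-bearing bridge carbon and the ring B or E carbon. The tetramer falls to a symmetrical dimer and two molecules of 3, which needs no protection. The distinction between inner rings (etherified) and outer rings (free) arises by itself. The forward step must alkylate 3 once, at carbon and not at oxygen.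

8 to 7. Six aryl O–CH2 ether bonds are cut. A free hydroxyl ortho to a benzylic sulfonium would expel the sulfur as a quinone methide and would itself capture the activated sulfur, so every oxygen of rings C and D must be capped. The demand is exhaustive etherification of hindered, hydrogen-bonded phenols.

7 to 5, two molecules of 4 and two of 6. The ring–CH2 and CH2–S bonds at the two free ring carbons are cut. This places the future bridge carbons and their sulfur handle in one operation. In the forward step 6 must trap the quinone methide faster than a second arene does.

5 to two molecules of 3 and one of 4. The two bonds of the central bridge carbon are cut, which uses the twofold symmetry. The condensation must stop at the dimer, which requires an excess of 3.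

3 to 1 and 2. The aryl–carbonyl bond is cut. Mono-acylation of 1 is self-limiting because the first acyl group deactivates the ring.

## Other disconnections considered

Alternative 1: The cut removes all twelve aryl C–O bonds of rings B to E. The oxygens are replaced by fluorine in the dodecafluoro tetraketone A1. In the forward key step A1 would react with sodium benzyloxide A2 to give the dodeca-O-benzyl tetramer core A3 by twelve SNAr reactions.
- In its favour: every fluorine of A1 is ortho or para to a ketone and so is activated. Fluoroarenes are not carbon nucleophiles, so the skeleton of A1 could be assembled by organometallic couplings with no bridge interchange and no over-condensation. The regiochemistry of SNAr is fixed by where the fluorines are. On this point the alternative is better than the chosen plan, which must control oxygen versus carbon attack and single versus multiple alkylation of an ambident phenol. It also avoids sulfur and transient stereocentres.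
- Against it: each alkoxy group introduced deactivates its ring towards the next substitution, so the third substitution on each ring would be slow, and twelve must go to completion on one molecule. Alkoxide may add to the doubly flanked ketones and cleave them in retro-Claisen fashion, or deprotonate the diarylmethane and α-keto positions. A1 needs a multistep assembly from a simple fluoroarene. A3 carries twelve identical ethers, so the inner and outer rings are no longer differentiated and its terminal carbons are weak nucleophiles. Debenzylation would have to precede the terminal bridging, which exposes all bridges to interchange.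
- Comparison: the skeleton assembly is more predictable mechanistically, but the end-game is less protected and the route is clearly longer than one that draws every ring from 1.

Alternative 2: The cut lies inside rings A and F: in each, the two bonds from the carbons flanking CMe2 to the other ring carbons. The benzyl-protected tetramer with a 3,5-dioxooctyl arm at each end, A4, would be silylated to the tetrakis(trimethylsilyl) bis-dienol ether A5. A5 would react with dimethylmalonyl dichloride A6 in a double [3+3] acylation–cyclisation to give the dodeca-O-benzyl ether of the target, A7, and hydrogenolysis would finish.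
- In its favour: the gem-dimethyl group arrives with the C3 electrophile, so number and position of the methyl groups are fixed. This is better than step 7 of the chosen plan. The terminal bridges already exist in the arms, so no formaldehyde chemistry touches the triones. The final hydrogenolysis is neutral, which is equal to or better than an acidic unveiling.
- Against it: after the first C-acylation at the terminal carbon, the ring can close through the enol oxygen as well as through the central carbon. Oxygen closure gives a six-membered enol lactone in place of the carbocycle, a common course for malonyl dichlorides. The four aryl butyl ketones of A4 are also enolisable and compete in silylation and acylation. Two cyclisations must succeed on one molecule. The disconnection says nothing about the three inner bridges: A4 still needs the whole tetramer core plus two arms.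
- Comparison: structurally cleaner at the end rings, mechanistically less certain in the ring closure, and several steps longer.

Alternative 3: The cut is the bond between each terminal bridge carbon and the ring A or F carbon, with the bridge carbon carried by the tetramer as a formyl group. The dodeca-O-methoxymethyl core dialdehyde A8 would condense with two molecules of 13 under amino acid catalysis, and a dihydropyridine hydride donor would reduce the alkylidene triones in situ. The product would be the dodeca-O-methoxymethyl ether of the target, A9.
- In its favour: the C1 unit is bound to the tetramer before 13 is added, so only cross-coupling is possible. The conditions are neutral and the reductive alkylation of cyclic 1,3-diones is well established. In directedness it equals step 8 of the chosen plan. It is better in one respect: there is no amine leaving group that could shuttle the C1 unit to 13.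
- Against it: the formyl groups of A8 sit between two acetal oxygens on hexasubstituted rings and are hindered. The alkylidene intermediate is a crowded, fully substituted alkene that may add a second 13 before it is reduced. The route needs formylation of both ends and protection of all twelve phenols, two to three extra steps, and twelve acetal cleavages next to the trione ends.
- Comparison: like alternative 2 it is an end-game only and could be combined with the chosen key step, at the cost of step count. The chosen plan uses the native nucleophilicity of the free ring B and E carbons and is shorter.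

Key step: step 5

Remarks on the chemistry:
- The end rings of 16 are written as one of several equivalent dienol–enone tautomers, and the target has no stereocentre.
- The structures of 8 and 11 agree atom by atom with the substitution pattern of 16 and need no correction.
- The design is refined at two points. In step 5 each activated sulfur is capped by a molecule of 3 before base is added. The MOM ethers of rings C and D are carried through the terminal bridging and removed only in the last step.
- Steps 2, 3, 5 and 8 are two-directional: each consumes two molecules of one partner per molecule of product. The second molecule is entered among the reagents that add atoms, so that every step balances as written.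

## Route

Step 1
Reactants: 1 phloroglucinol; 2 butanoyl chloride
Product: 3 1-(2,4,6-trihydroxyphenyl)butan-1-one
Conditions: AlCl3 (4 equiv), PhNO2/CH2Cl2, 0 → 50 °C; aq. HCl work-up
Reagents that add atoms: none
Why: Friedel–Crafts C-acylation of the symmetrical triol; the first acyl group deactivates the ring, so mono-acylation should dominate.

Step 2
Reactants: 3 1-(2,4,6-trihydroxyphenyl)butan-1-one (two molecules per molecule of product); 4 formaldehyde
Product: 5 1,1'-[methylenebis(2,4,6-trihydroxybenzene-3,1-diyl)]di(butan-1-one) (methylene-bridged dimer; future rings C and D)
Conditions: 4 (37% aq., 0.25 equiv per 3), cat. H2SO4, EtOH/H2O, 20 °C; unreacted 3 recovered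
Reagents that add atoms: second molecule of 3 1-(2,4,6-trihydroxyphenyl)butan-1-one, CCCC(=O)c1c(O)cc(O)cc1O
Why: Acid-catalysed hydroxymethylation and Friedel–Crafts alkylation (phenol–formaldehyde condensation) joins two molecules of 3 through one carbon of 4 with loss of water; the fourfold excess of 3 over 4 should hold the condensation at the dimer.

Step 3
Reactants: 5 methylene-bridged dimer; 4 formaldehyde (two molecules); 6 thiophenol (two molecules)
Product: 7 dimer 5 carrying a phenylsulfanylmethyl group on the free carbon of each ring (bis(phenylthiomethyl) hexaol)
Conditions: 4 (37% aq., 3 equiv), 6 (5 equiv), Et3N (0.5 equiv), EtOH, 50 °C, N2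
Reagents that add atoms: second molecule of 4 formaldehyde, C=O; second molecule of 6 thiophenol, Sc1ccccc1
Why: Thiol variant of the phenolic Mannich reaction, once on each ring: hydroxymethylation ortho to OH, loss of water to the o-quinone methide and conjugate addition of thiolate; excess thiol should outcompete arene nucleophiles, so no further methylene bridges form.

Step 4
Reactants: 7 bis(phenylthiomethyl) hexaol
Product: 8 hexakis(methoxymethyl) ether of 7 (key-step precursor)
Conditions: NaH (8 equiv), MOMCl (9 equiv), DMF, 0 → 20 °C
Reagents that add atoms: chloromethyl methyl ether (MOMCl; six molecules, one per hydroxyl), COCCl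
Why: Williamson-type O-alkylation of the hexaphenoxide by a hard, oxocarbenium-like electrophile, which favours oxygen over the fully substituted ring carbons; NaH is used because the hydroxyls ortho to the ketones are hydrogen-bonded and react sluggishly with amine bases.

Step 5
Reactants: 8 hexa-O-MOM bis(phenylthiomethyl) dimer; 3 1-(2,4,6-trihydroxyphenyl)butan-1-one (two molecules enter the product; used in excess)
Product: 11 tetramer core B–C–D–E with a phenylsulfanyl group on each of the two new bridge carbons (MOM ethers on rings C and D; mixture of diastereomers), via bis(succinimidosulfonium) dichloride 9 (not isolated), via bis(aryloxysulfonium) dichloride 10 (not isolated)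
Conditions: NCS (2.1 equiv), CH2Cl2, −40 °C; then 3 (8 equiv) in THF, −40 °C; then Et3N (12 equiv), −40 → 0 °C
Reagents that add atoms: second molecule of 3 1-(2,4,6-trihydroxyphenyl)butan-1-one, CCCC(=O)c1c(O)cc(O)cc1O
Why: NCS activates each sulfur as the succinimidosulfonium salt 9, and the non-chelated 4-hydroxyl of 3, the most acidic and most nucleophilic oxygen of the monomer, displaces succinimide at sulfur to give the aryloxysulfonium salt 10. Et3N then removes a proton from the benzylic carbon, the only carbon next to sulfur that carries hydrogen, and the ylide undergoes a [2,3]-sigmatropic shift through a five-membered transition state that breaks the S–O bond and joins the bridge carbon to the ring carbon ortho to the tethering oxygen; tautomerisation of the cyclohexadienone restores the phenol. The closest known reaction type is the Gassman ortho-alkylation of phenols, a Sommelet–Hauser-type rearrangement of aryloxysulfonium ylides. No ring is closed. The two sulfur-bearing carbons are new stereocentres formed without control, which does not matter because step 6 turns both into CH2. The step needs carbon rather than oxygen or ipso alkylation, which follows from the cyclic transition state; both ortho carbons of the 4-hydroxyl are equivalent, and a tether through a 2-hydroxyl would deliver to the same carbon. It needs mono-alkylation of 3, which should hold because every sulfonium is capped by a molecule of 3, present in large excess, before base is added; it also needs inert rings C and D, and their full substitution and MOM protection exclude ring chlorination and quinone methide collapse. Should 9 or 10 instead collapse to a thionium ion, Friedel–Crafts attack of 3 at the same ring carbon gives the same product.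

Step 6
Reactants: 11 bis(phenylsulfanyl) tetramer core
Product: 12 hexa-O-MOM tetramer B–C–D–E (rings C and D etherified; rings B and E free)
Conditions: Raney Ni (W-2, deactivated in acetone), EtOH/THF, 20 °C
Reagents that add atoms: none
Why: Raney Ni desulfurisation (hydrogenolysis) of the two doubly benzylic C–S bonds; deactivated catalyst at room temperature should leave the hindered or hydrogen-bonded aryl ketones and the MOM ethers alone, and it removes both transient stereocentres.

Step 7
Reactants: 3 1-(2,4,6-trihydroxyphenyl)butan-1-one
Product: 13 butyrylfilicinic acid (2-butanoyl-3,5-dihydroxy-4,4-dimethylcyclohexa-2,5-dien-1-one)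
Conditions: NaOMe (3 equiv), MeI (2.2 equiv), MeOH, 0 → 20 °C
Reagents that add atoms: iodomethane (two molecules), CI
Why: Dearomatising double C-methylation of the phloroglucinol anion at one ring carbon; mono-, tri- and tetramethyl congeners are expected and are removed by chromatography and crystallisation, which is acceptable for a one-step branch from cheap material.

Step 8
Reactants: 12 hexa-O-MOM tetramer; 13 butyrylfilicinic acid (two molecules enter the product; used in excess)
Product: 15 hexa-O-MOM ether of the target (MOM on all hydroxyls of rings C and D), via bis(dimethylaminomethyl) tetramer 14 (not isolated)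
Conditions: CH2=NMe2+ I− (2.2 equiv), Et3N (2.2 equiv), MeCN, 0 → 20 °C; then 13 (5 equiv), 60 °C
Reagents that add atoms: dimethylmethyleneammonium iodide (Eschenmoser's salt; two molecules, each leaves one CH2), C=[N+](C)C.[I-]; second molecule of 13 butyrylfilicinic acid, CCCC(=O)C1=C(O)C(C)(C)C(O)=CC1=O
Why: Mannich aminomethylation at the only free aromatic carbon of rings B and E, then thermal loss of dimethylamine to the o-quinone methide and Michael addition of the enol carbon of 13 at each end; 14 has no free aromatic C–H, so the tetramer cannot couple with itself, and the MOM ethers keep rings C and D from tautomerising, so the inner bridges cannot interchange.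

Step 9
Reactants: 15 hexa-O-MOM ether of the target
Product: 16 target CNP0237140.0
Conditions: HCl (ca. 1 M in MeOH), MeOH/THF, 20 → 40 °C
Reagents that add atoms: none
Why: Acid-catalysed acetal exchange (MOM ether cleavage) in methanol; 15 has no nucleophilic ring C–H left, so the liberated formaldehyde acetal cannot form new bridges, and dilute acid near room temperature should not cyclodehydrate the trione ends.

## Compound list

1 | phloroglucinol (benzene-1,3,5-triol) | Oc1cc(O)cc(O)c1 | starting material
2 | butanoyl chloride | CCCC(=O)Cl | starting material
3 | 1-(2,4,6-trihydroxyphenyl)butan-1-one (monomer ketone) | CCCC(=O)c1c(O)cc(O)cc1O | intermediate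
4 | formaldehyde | C=O | starting material
5 | 1,1'-[methylenebis(2,4,6-trihydroxybenzene-3,1-diyl)]di(butan-1-one) (rings C and D dimer) | CCCC(=O)c1c(O)cc(O)c(Cc2c(O)cc(O)c(C(=O)CCC)c2O)c1O | intermediate
6 | thiophenol (benzenethiol) | Sc1ccccc1 | starting material
7 | dimer 5 with a phenylsulfanylmethyl group on the remaining carbon of each ring | CCCC(=O)c1c(O)c(CSc2ccccc2)c(O)c(Cc3c(O)c(CSc4ccccc4)c(O)c(C(=O)CCC)c3O)c1O | intermediate
8 | hexakis(methoxymethyl) ether of 7 (key-step precursor) | CCCC(=O)c1c(OCOC)c(CSc2ccccc2)c(OCOC)c(Cc3c(OCOC)c(CSc4ccccc4)c(OCOC)c(C(=O)CCC)c3OCOC)c1OCOC | intermediate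
9 | bis(succinimidosulfonium) dichloride of 8 (each S bears phenyl, the benzylic CH2 and N-succinimidyl) | CCCC(=O)c1c(OCOC)c(C[S+](c2ccccc2)N2C(=O)CCC2=O)c(OCOC)c(Cc3c(OCOC)c(C[S+](c4ccccc4)N4C(=O)CCC4=O)c(OCOC)c(C(=O)CCC)c3OCOC)c1OCOC.[Cl-].[Cl-] | intermediate
10 | bis(aryloxysulfonium) dichloride (each S bears phenyl, the benzylic CH2 and the 4-oxygen of a molecule of 3) | CCCC(=O)c1c(OCOC)c(C[S+](c2ccccc2)Oc2cc(O)c(C(=O)CCC)c(O)c2)c(OCOC)c(Cc3c(OCOC)c(C[S+](c4ccccc4)Oc4cc(O)c(C(=O)CCC)c(O)c4)c(OCOC)c(C(=O)CCC)c3OCOC)c1OCOC.[Cl-].[Cl-] | intermediate
11 | tetramer core B–C–D–E, PhS on the B–C and D–E bridge carbons, MOM on rings C and D, rings B and E free (both CH(SPh) centres unassigned, mixture of diastereomers) | CCCC(=O)c1c(O)cc(O)c(C(Sc2ccccc2)c2c(OCOC)c(Cc3c(OCOC)c(C(Sc4ccccc4)c4c(O)cc(O)c(C(=O)CCC)c4O)c(OCOC)c(C(=O)CCC)c3OCOC)c(OCOC)c(C(=O)CCC)c2OCOC)c1O | intermediate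
12 | hexa-O-MOM tetramer B–C–D–E with three CH2 bridges, rings B and E free | CCCC(=O)c1c(O)cc(O)c(Cc2c(OCOC)c(Cc3c(OCOC)c(Cc4c(O)cc(O)c(C(=O)CCC)c4O)c(OCOC)c(C(=O)CCC)c3OCOC)c(OCOC)c(C(=O)CCC)c2OCOC)c1O | intermediate
13 | butyrylfilicinic acid (2-butanoyl-3,5-dihydroxy-4,4-dimethylcyclohexa-2,5-dien-1-one) | CCCC(=O)C1=C(O)C(C)(C)C(O)=CC1=O | intermediate
14 | 12 with a dimethylaminomethyl group on the free carbon of rings B and E | CCCC(=O)c1c(O)c(CN(C)C)c(O)c(Cc2c(OCOC)c(Cc3c(OCOC)c(Cc4c(O)c(CN(C)C)c(O)c(C(=O)CCC)c4O)c(OCOC)c(C(=O)CCC)c3OCOC)c(OCOC)c(C(=O)CCC)c2OCOC)c1O | intermediate
15 | hexamer A–F with MOM ethers on all six hydroxyls of rings C and D | CCCC(=O)C1=C(O)C(C)(C)C(O)=C(Cc2c(O)c(Cc3c(OCOC)c(Cc4c(OCOC)c(Cc5c(O)c(CC6=C(O)C(C)(C)C(O)=C(C(=O)CCC)C6=O)c(O)c(C(=O)CCC)c5O)c(OCOC)c(C(=O)CCC)c4OCOC)c(OCOC)c(C(=O)CCC)c3OCOC)c(O)c(C(=O)CCC)c2O)C1=O | intermediate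
16 | CNP0237140.0 (hexamer A–F, no stereocentre) | CCCC(=O)C1=C(O)C(C)(C)C(O)=C(Cc2c(O)c(Cc3c(O)c(Cc4c(O)c(Cc5c(O)c(CC6=C(O)C(C)(C)C(O)=C(C(=O)CCC)C6=O)c(O)c(C(=O)CCC)c5O)c(O)c(C(=O)CCC)c4O)c(O)c(C(=O)CCC)c3O)c(O)c(C(=O)CCC)c2O)C1=O | target

## Step count and least certain steps

Total step count: 9. Longest linear sequence: 8 steps (steps 1, 2, 3, 4, 5, 6, 8, 9 from 1); step 7 is a one-step branch from 3.

Step 5 (key step). What may go wrong:
- Pummerer-type loss of HCl from the activated sulfide, or heterolysis of the electron-rich benzylic C–S bond, before the phenol has bound to sulfur. An ortho acetal oxygen could then attack the benzylic carbon.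
- A charge-accelerated [3,3] shift of the aryloxysulfonium onto the S-phenyl ring if base is added late.
- Chlorination of 3 by unconsumed NCS.
- Capture of two sulfonium centres by one monomer, leading to oligomers.
- Base-induced loss of thiophenolate from 11 to a quinone methide that adds a second 3.

Fallback: the approach changes from the sigmatropic shift to an intermolecular Pummerer alkylation. Setting out from 8, both sulfides are oxidised with mCPBA (2 equiv, −78 °C) to the bis-sulfoxide F1. F1 is activated with trifluoroacetic anhydride and 2,6-lutidine in CH2Cl2, and the thionium ions so formed alkylate an excess of 3 in a Friedel–Crafts-type aromatic substitution at the same ring carbon. The fallback comes back to the route at 11.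

Step 8. What may go wrong:
- Retro-Mannich transfer of the aminomethyl unit from 14 to 13. This consumes 13 as its methylene-bridged self-dimer and regenerates free aromatic carbons that can then join two tetramers.
- Oxygen instead of carbon attack of 13 on the quinone methide.
- Sluggish loss of the amine.

Fallback: the polarity is inverted to the classical three-component condensation. Setting out from 12 and a large excess of 13, aqueous 4 is added in dilute methanolic KOH at 0 → 20 °C. The methylene trione is then generated from 13 and trapped by the phenoxide carbons of rings B and E, and the fallback comes back at 15. It makes no new compound (F0). The MOM ethers of rings C and D still protect the inner bridges under these basic conditions.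

Step 9. What may go wrong:
- Incomplete cleavage of the two acetals per ring that lie between two benzylic groups.
- Acid-induced cyclodehydration of a trione end onto the neighbouring phenol.
- Acid-induced retro-Michael cleavage of the terminal bridges.

Fallback: the order of unveiling and bridging is inverted. Setting out from 12, the six acetals are cleaved with ZnBr2 and n-PrSH in CH2Cl2 at 0 °C, where the thiol traps the methoxymethyl cation so that the free ring carbons are not bridged. This gives the free tetramer F2. F2 is aminomethylated with dimethylmethyleneammonium iodide and Et3N to the bis(dimethylaminomethyl) tetramer F3, which is heated with excess 13 as in step 8. The fallback arrives directly at 16, and no acid touches the finished hexamer. The price is that the inner bridges are unprotected during the coupling.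

Step 6. What may go wrong:
- Over-reduction of aryl ketones to carbinols.
- Incomplete desulfurisation because the polyphenol adsorbs on the metal.

Fallback: a radical chain reduction replaces the surface hydrogenolysis. Setting out from 11, Bu3SnH and AIBN in toluene at 80 °C cleave the doubly benzylic C–S bonds through stabilised diarylmethyl radicals and do not reduce ketones. The fallback comes back at 12 and makes no new compound (F0).

Step 2. What may go wrong:
- Over-condensation to trimers and higher oligomers, because 5 keeps one free carbon on each ring.

Fallback: the order of the two formaldehyde steps is inverted. Setting out from 3, reaction with limiting 4 and 6 (Et3N, EtOH) gives the mono(phenylsulfanylmethyl) ketone F4, which has a single free ring carbon. Acid-catalysed condensation of two molecules of F4 with 4 can then stop only at the dimer. The fallback comes back at 7 and bypasses 5.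

Step 7. What may go wrong:
- Poor selectivity between mono-, di-, tri- and tetra-C-methylation, and some O-methylation.

Fallback: one ring carbon is blocked before methylation. Setting out from 3, a second Friedel–Crafts acylation with 2 and AlCl3 gives the diketone F5 (2,4-dibutanoylphloroglucinol), which has only one nucleophilic ring carbon. NaOMe and MeI then give the dibutanoyl trione F6. Partial acid deacylation (ca. 80% H2SO4, 60–80 °C), which cleaves one butanoyl group, comes back to the route at 13.

## Further compounds

F1 | step 5 | bis-sulfoxide of 8 (both S-oxides, mixture of diastereomers at sulfur) | CCCC(=O)c1c(OCOC)c(CS(=O)c2ccccc2)c(OCOC)c(Cc3c(OCOC)c(CS(=O)c4ccccc4)c(OCOC)c(C(=O)CCC)c3OCOC)c1OCOC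
F0 | step 8 | none | none
F2 | step 9 | free tetramer B–C–D–E (all twelve hydroxyls free) | CCCC(=O)c1c(O)cc(O)c(Cc2c(O)c(Cc3c(O)c(Cc4c(O)cc(O)c(C(=O)CCC)c4O)c(O)c(C(=O)CCC)c3O)c(O)c(C(=O)CCC)c2O)c1O
F3 | step 9 | F2 with a dimethylaminomethyl group on the free carbon of rings B and E | CCCC(=O)c1c(O)c(CN(C)C)c(O)c(Cc2c(O)c(Cc3c(O)c(Cc4c(O)c(CN(C)C)c(O)c(C(=O)CCC)c4O)c(O)c(C(=O)CCC)c3O)c(O)c(C(=O)CCC)c2O)c1O
F0 | step 6 | none | none
F4 | step 2 | 1-{2,4,6-trihydroxy-3-[(phenylsulfanyl)methyl]phenyl}butan-1-one | CCCC(=O)c1c(O)cc(O)c(CSc2ccccc2)c1O
F5 | step 7 | 1,1'-(2,4,6-trihydroxy-1,3-phenylene)di(butan-1-one) | CCCC(=O)c1c(O)cc(O)c(C(=O)CCC)c1O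
F6 | step 7 | 2,6-dibutanoyl-3,5-dihydroxy-4,4-dimethylcyclohexa-2,5-dien-1-one | CCCC(=O)C1=C(O)C(C)(C)C(O)=C(C(=O)CCC)C1=O
A1 | alternative 1 | dodecafluoro tetraketone (rings B to E with F in place of every OH) | CCCC(=O)c1c(F)cc(F)c(Cc2c(F)c(Cc3c(F)c(Cc4c(F)cc(F)c(C(=O)CCC)c4F)c(F)c(C(=O)CCC)c3F)c(F)c(C(=O)CCC)c2F)c1F
A2 | alternative 1 | sodium benzyloxide | [Na+].[O-]Cc1ccccc1
A3 | alternative 1 | dodeca-O-benzyl tetramer core | CCCC(=O)c1c(OCc5ccccc5)cc(OCc5ccccc5)c(Cc2c(OCc5ccccc5)c(Cc3c(OCc5ccccc5)c(Cc4c(OCc5ccccc5)cc(OCc5ccccc5)c(C(=O)CCC)c4OCc5ccccc5)c(OCc5ccccc5)c(C(=O)CCC)c3OCc5ccccc5)c(OCc5ccccc5)c(C(=O)CCC)c2OCc5ccccc5)c1OCc5ccccc5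
A4 | alternative 2 | dodeca-O-benzyl tetramer with a 3,5-dioxooctyl arm on the terminal carbon of rings B and E | CCCC(=O)c1c(OCc5ccccc5)c(CCC(=O)CC(=O)CCC)c(OCc5ccccc5)c(Cc2c(OCc5ccccc5)c(Cc3c(OCc5ccccc5)c(Cc4c(OCc5ccccc5)c(CCC(=O)CC(=O)CCC)c(OCc5ccccc5)c(C(=O)CCC)c4OCc5ccccc5)c(OCc5ccccc5)c(C(=O)CCC)c3OCc5ccccc5)c(OCc5ccccc5)c(C(=O)CCC)c2OCc5ccccc5)c1OCc5ccccc5
A5 | alternative 2 | tetrakis(trimethylsilyl) bis-dienol ether of A4 (alkene geometry unassigned) | CCCC(=O)c1c(OCc5ccccc5)c(CC=C(O[Si](C)(C)C)C=C(O[Si](C)(C)C)CCC)c(OCc5ccccc5)c(Cc2c(OCc5ccccc5)c(Cc3c(OCc5ccccc5)c(Cc4c(OCc5ccccc5)c(CC=C(O[Si](C)(C)C)C=C(O[Si](C)(C)C)CCC)c(OCc5ccccc5)c(C(=O)CCC)c4OCc5ccccc5)c(OCc5ccccc5)c(C(=O)CCC)c3OCc5ccccc5)c(OCc5ccccc5)c(C(=O)CCC)c2OCc5ccccc5)c1OCc5ccccc5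
A6 | alternative 2 | dimethylmalonyl dichloride | CC(C)(C(=O)Cl)C(=O)Cl
A7 | alternative 2 | dodeca-O-benzyl ether of the target | CCCC(=O)C1=C(O)C(C)(C)C(O)=C(Cc2c(OCc7ccccc7)c(Cc3c(OCc7ccccc7)c(Cc4c(OCc7ccccc7)c(Cc5c(OCc7ccccc7)c(CC6=C(O)C(C)(C)C(O)=C(C(=O)CCC)C6=O)c(OCc7ccccc7)c(C(=O)CCC)c5OCc7ccccc7)c(OCc7ccccc7)c(C(=O)CCC)c4OCc7ccccc7)c(OCc7ccccc7)c(C(=O)CCC)c3OCc7ccccc7)c(OCc7ccccc7)c(C(=O)CCC)c2OCc7ccccc7)C1=O
A8 | alternative 3 | dodeca-O-methoxymethyl core dialdehyde (formyl on the terminal carbon of rings B and E) | O=Cc1c(OCOC)c(Cc2c(OCOC)c(Cc3c(OCOC)c(Cc4c(OCOC)c(C=O)c(OCOC)c(C(=O)CCC)c4OCOC)c(OCOC)c(C(=O)CCC)c3OCOC)c(OCOC)c(C(=O)CCC)c2OCOC)c(OCOC)c(C(=O)CCC)c1OCOC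
A9 | alternative 3 | dodeca-O-methoxymethyl ether of the target | CCCC(=O)C1=C(O)C(C)(C)C(O)=C(Cc2c(OCOC)c(Cc3c(OCOC)c(Cc4c(OCOC)c(Cc5c(OCOC)c(CC6=C(O)C(C)(C)C(O)=C(C(=O)CCC)C6=O)c(OCOC)c(C(=O)CCC)c5OCOC)c(OCOC)c(C(=O)CCC)c4OCOC)c(OCOC)c(C(=O)CCC)c3OCOC)c(OCOC)c(C(=O)CCC)c2OCOC)C1=O
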